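In a one-step world every partner makes one product, so the east run's c(partner) allows 27.5% of the substrates charged as product, but the east readings stand at 7.3% left-handed product after 12.0 min.

| flask | left-handed substrate | right-handed substrate | partner | free catalyst | remark | time |
|---|---|---|---|---|---|---|
| east | 0.010 M | 0.010 M | 0.0055 M | 0.41 mM | run made earlier |  |
| west | 0.010 M | 0.010 M | 0.022 M | 0.41 mM | run made earlier |  |
| south | 0.010 M | 0.010 M | 0.011 M | 0.20 mM | run made earlier |  |
| flask | 0.010 M | 0.010 M | 0.0110 M | 0.41 mM |  | 25 min |

| run | time / min | left-handed substrate / % | right-handed substrate / % | left-handed product / % |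
|---|---|---|---|---|
| east | 3.00 | 43.3 | 49.4 | 5.0 |
| east | 6.00 | 41.9 | 49.5 | 6.4 |
| east | 8.00 | 41.6 | 49.4 | 7.4 |
| east | 12.0 | 41.8 | 49.1 | 7.3 |
| east | 15.0 | 42.4 | 48.8 | 7.1 |
| east | 20.0 | 41.6 | 49.2 | 6.8 |
| west | 1.00 | 38.8 | 48.8 | 9.8 |
| west | 3.00 | 30.3 | 47.8 | 18.8 |
| west | 6.00 | 28.7 | 47.7 | 20.6 |
| west | 8.00 | 28.4 | 46.8 | 21.1 |
| west | 12.0 | 27.6 | 47.4 | 21.0 |
| west | 15.0 | 27.0 | 48.5 | 22.3 |
| west | 20.0 | 26.8 | 47.2 | 22.0 |
| south | 1.50 | 46.2 | 49.8 | 3.9 |
| south | 3.00 | 43.8 | 48.8 | 6.2 |
| south | 6.00 | 41.9 | 48.5 | 7.1 |
| south | 10.0 | 41.7 | 49.9 | 7.8 |
| south | 20.0 | 42.0 | 49.2 | 8.8 |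

(readings scatter by 0.5 percentage points)

- free catalyst is single-handed; left-handed substrate and right-handed substrate are mirror images of each other, charged as a racemate, each of them at the stated concentration
- an excess is below zero if the other one leads

- part of the left-handed substrate and right-handed substrate charged together that has reacted at 25 min
- excess of left-handed product over right-handed product in the product at 25 min
- excess of right-handed substrate over left-handed substrate among what is left of the two at 25 min

So I read a partner yield: left-handed product at the stall per partner charged. East gives 0.265. West, with the same catalyst and more partner, gives a lower 0.200. South, with about half the catalyst and 0.011 M of partner, gives 0.160. These are readings, and each reading scatters by 0.5 percentage points.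

The flask has the catalyst of east and west, and its partner charge is the geometric mean of theirs, 0.0110 M, so it stands midway on a log scale of partner and I take the mean of their yields, 0.233, as the partner yield of the flask. That gives 12.8% left-handed product.

The forecast says 14.5% reacted, a product excess of 82% and a substrate excess of 14%, on the ground that “the plateau scales with catalyst charge, so the catalyst dies”. Its reacted part counts substrate, while my figure counts one product, so the two are different quantities.

The flask gives 15.3% reacted, a product excess of 83.1% and a substrate excess of 14.7%.

    partner + catalyst intermediate B → free catalyst + right-handed product (k = 5.00 /M/s)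
    partner + catalyst intermediate A → free catalyst + left-handed product (k = 10.0 /M/s)
    2 free catalyst ⇌ resting dimer, settled at all times (K = 2100 /M)
    free catalyst + left-handed substrate ⇌ catalyst intermediate A (K = 280 /M, k = 430 /M/s)
    partner → decomposed reagent (k = 0.00620 /s)
    2 partner → self-condensation product (k = 0.0990 /M/s)
    free catalyst + right-handed substrate ⇌ catalyst intermediate B (K = 43.0 /M, k = 190 /M/s)

At 25.0 min the flask's partner, the limiting reagent, stands at 0%, with 0.00702 M of decomposed reagent and free catalyst at 25.7% of the catalyst charged. Its 12.8% left-handed product is a partner yield of 0.233, against 0.233. Drawn on the same log scale from 0.233 toward west's 0.200, the yield at the 0.019 M partner of the neighbour flask is 0.207, so 19.7% left-handed product, and that neighbour flask gives 19.7%.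

The numbers in the tables stem from a simulated flask on assumed constants.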